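I read the solid substrate of this flask as a pump more than as a charged reagent, because by 20 h dissolution into an empty solution delivers 75.6% of the charge, less than the charge itself.

    intermediate C → side product B (k1 = 0.056 h⁻¹)
    intermediate B → side product A (k2 = 0.094 h⁻¹)
    intermediate B → decomposed reagent (k3 = 0.064 h⁻¹)
    solid substrate ⇌ starting material, rate k4*(cs4 - [starting material]) while solid is left; crystals form when [starting material] > cs4 (cs4 = 0.21 M, k4 = 0.090 h⁻¹)
    intermediate A ⇌ intermediate C (K5 = 0.16, k5 = 0.0094 h⁻¹)
    starting material → target (k6 = 0.069 h⁻¹)
    capture agent + intermediate A → trapped intermediate (k7 = 0.30 L mol⁻¹ h⁻¹)
    starting material ⇌ intermediate B (K8 = 2.3, k8 = 0.040 h⁻¹)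
    intermediate B ⇌ intermediate A (k9 = 0.040 h⁻¹)
    starting material ⇌ intermediate A (K10 = 0.12, k10 = 0.028 h⁻¹)

solid substrate 0.50 M; capture agent 0.0500 M; time 20 h

* the target standing at 20 h, as a percentage of the solid substrate charged
* the change that raises the amount of target at 20 h, in percent of the solid substrate charged most ("none" if none brings more than 2 percentage points) (larch / elm / none)
* amount of target at 20 h, in percent of the solid substrate charged, after elm

- as a solid, counted per litre of solution: solid substrate
- at the start none of the solid substrate is in solution
- run time (flask): 20 h

- larch: doubling the dissolution coefficient of step 4, all else as stated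
- elm: doubling the solubility in step 4, all else as stated

So I call that figure the ceiling, and the charge enters it as a divisor. But the solution does not stay empty: dissolved starting material slows its own feed, at coefficient 0.090 h⁻¹, and this acts as an exit beside the ways to target, intermediate B and intermediate A. Setting aside the returns from the intermediates, these exits sum to 0.227 h⁻¹. The zero of my scale is 4 equal exits at 25.0% each, and the target holds 30.4%, more than that. Its production also trails by a lag of 4.41 h, as in a coupled assay.

So I carry the target's share of the ceiling, which is the exit share times the part of the run past the lag: 23.7%. This gives me 17.9% target. I leave out the capture agent, because the half-life of intermediate A by step 7 alone, 46 h, is longer than the run.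

Elm doubles the solubility in step 4, so it doubles the ceiling and keeps the share, which gives 35.8%, although the doubled ceiling of 151% stands past the charge, so the solid may not last. Larch doubles the dissolution coefficient of step 4, which doubles the ceiling too, but it raises the exits to 0.317 h⁻¹ and cuts the share to 18.3%, which gives 27.7%. Since elm stands higher than larch, I choose elm.

The forecast says 18.7%, elm and 37.3%, on the ground that “Doubling the solubility doubles the driving source”.

The flask gives 18.6%, and elm, at 37.2%, gains 19 percentage points against 9.9 points for larch. In this flask 48.7% of the solid substrate still stands at 20.0 h. The neighbour flask charged with 1.2 M shrinks the ceiling to 31.5%, and the same share of 23.7% makes that 7.47% target; that flask holds 7.76% at 20.0 h.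

The constants were drawn at random within sensible limits; no experiment stands behind them.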